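**Retrosynthetic overview**

1. The only ring, the 1,2‑dioxane, is closed last by 6‑exo peroxy‑Michael addition of the C6 hydroperoxide onto an (E)‑2‑methyl enoate; C3 and C2 arise in that step.
2. Both tertiary C–OO centres (C6, C14) come from tertiary alcohols by one OH→OOH exchange with inversion; the alcohols are the carbinol carbons of two molecules of (R)‑linalool.
3. C11–C12 is made by a visible‑light nickel/photoredox deoxygenative C(sp3)–C(sp3) coupling of the linalool‑derived 1,3‑diol with (S)‑1‑bromo‑3‑chloro‑2‑methylpropane, which brings C10.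
4. C8–C9 is made by B‑alkyl Suzuki coupling of the vinyl group of a linalool‑derived enoate (ozonolysis/Wittig) with the resulting primary iodide.
5. Ring order: one ring, formed in the final step.

Assumption: (R)‑(−)‑linalool (≥97% ee), Roche‑ester‑derived (S)‑1‑bromo‑3‑chloro‑2‑methylpropane and the Wittig ylide are purchased; carbons are numbered C1 (ester carbonyl) to C18 along the main chain of the target.

**Step 1**
Reactants: 1 (R)‑(−)‑linalool, (3R)‑3,7‑dimethylocta‑1,6‑dien‑3‑ol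
Product: 3 (3R)‑3,7‑dimethyloct‑6‑ene‑1,3‑diol, via B‑alkyl‑9‑BBN adduct 2 (not isolated)
Conditions: 9‑BBN, THF, 0 °C→rt; then NaOH (3 M), 30% H2O2, 0 °C→rt
Reagents that add atoms: hydrogen peroxide, OO
Why: Brown hydroboration–oxidation, in which 9‑BBN adds anti‑Markovnikov to the monosubstituted vinyl group only (the trisubstituted alkene is far slower) and the bought carbinol centre (future C14) is not touched.

**Step 2**
Reactants: 3 (3R)‑3,7‑dimethyloct‑6‑ene‑1,3‑diol; 4 (S)‑1‑bromo‑3‑chloro‑2‑methylpropane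
Product: 6 (2R,6S)‑1‑chloro‑2,6,10‑trimethylundec‑9‑en‑6‑ol, via alkoxybenzoxazoline adduct 5 (not isolated)
Conditions: 5,7‑di‑tert‑butyl‑3‑phenylbenzoxazolium tetrafluoroborate, pyridine, MTBE, rt; then 4, Ir(ppy)2(dtbbpy)PF6 (1 mol%), NiBr2(dtbbpy) (5 mol%), quinuclidine, DMA, 450 nm LEDs, rt
Reagents that add atoms: none
Why: Metallaphotoredox deoxygenative C(sp3)–C(sp3) cross‑coupling, in which only the primary hydroxyl condenses with the benzoxazolium salt, photocatalytic oxidation and β‑scission of 5 release the C12 radical, and nickel joins it to the C–Br end of 4 (C–Cl inert), forming the key C11–C12 bond without touching C10 (bought in 4) or the carbinol centre.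

**Step 3**
Reactants: 6 (2R,6S)‑1‑chloro‑2,6,10‑trimethylundec‑9‑en‑6‑ol
Product: 7 (2R,6S)‑1‑iodo‑2,6,10‑trimethylundec‑9‑en‑6‑ol
Conditions: NaI, 2‑butanone, 80 °C
Reagents that add atoms: sodium iodide, [Na+].[I-]
Why: Finkelstein halide exchange (SN2 at the primary carbon, driven by precipitation of NaCl), with no stereocentre involved.

**Step 4**
Reactants: 1 (R)‑(−)‑linalool; 8 methyl 2‑(triphenyl‑λ5‑phosphanylidene)propanoate
Product: 10 methyl (2E,6R)‑6‑hydroxy‑2,6‑dimethylocta‑2,7‑dienoate, via lactol 9 (not isolated)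
Conditions: O3 (1 equiv), CH2Cl2, −78 °C; Me2S, −78 °C→rt; then 8, CH2Cl2, 40 °C
Reagents that add atoms: none
Why: Chemoselective ozonolysis of the electron‑rich trisubstituted alkene (the vinyl group survives one equivalent of ozone) gives lactol 9, whose open hydroxy aldehyde undergoes Wittig olefination with the stabilised ylide to the (E)‑enoate, leaving the bought carbinol centre (future C6) untouched.

**Step 5**
Reactants: 10 methyl (2E,6R)‑6‑hydroxy‑2,6‑dimethylocta‑2,7‑dienoate; 7 (2R,6S)‑1‑iodo‑2,6,10‑trimethylundec‑9‑en‑6‑ol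
Product: 12 methyl (2E,6S,10R,14S)‑6,14‑dihydroxy‑2,6,10,14,18‑pentamethylnonadeca‑2,17‑dienoate, via alkylborane 11 (not isolated)
Conditions: 9‑BBN, THF, rt; then 7, Pd(PPh3)4 (5 mol%), K3PO4, dioxane, 60 °C
Reagents that add atoms: none
Why: Suzuki–Miyaura B‑alkyl sp3–sp3 cross‑coupling, in which 9‑BBN hydroborates only the vinyl group of 10 and zerovalent palladium couples the primary alkylborane with the primary iodide to form C8–C9, leaving all three bought stereocentres unaffected.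

**Step 6**
Reactants: 12 methyl (2E,6S,10R,14S)‑6,14‑dihydroxy‑2,6,10,14,18‑pentamethylnonadeca‑2,17‑dienoate
Product: 15 methyl (2E,6R,10R,14R)‑6,14‑dihydroperoxy‑2,6,10,14,18‑pentamethylnonadeca‑2,17‑dienoate, via bis‑phosphinite 13 (not isolated), via bis‑phosphonium phenoxide 14 (not isolated)
Conditions: Ph2PCl, Et3N, DMAP (cat.), toluene, rt, filter; then 2,6‑dimethyl‑1,4‑benzoquinone, CH2Cl2, −40 °C; then anhydrous H2O2 in Et2O, −40 °C→rt
Reagents that add atoms: hydrogen peroxide, OO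
Why: Proposed new method: a Mukaiyama‑type oxidation–reduction condensation with hydrogen peroxide as pronucleophile, in which each tert‑alkyl diphenylphosphinite adds to the quinone to give an aryloxy(alkoxy)phosphonium phenoxide (all trivalent phosphorus is consumed before peroxide is added), the phenoxide deprotonates H2O2 (pKa 11.6, like the phenols already used), and HOO−, an α‑effect nucleophile, displaces diphenylphosphinate from the tertiary carbon within the ion pair with inversion, turning (6S,14S)‑12 into (6R,14R)‑15 and so setting C6 and C14 from the bought linalool carbinols; the closest known reactions are the quinone‑mediated stereoinvertive esterification, etherification and azidation of tertiary alcohols via alkoxydiphenylphosphines and the invertive opening of tertiary oxetanes by H2O2.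

**Step 7**
Reactants: 15 methyl (2E,6R,10R,14R)‑6,14‑dihydroperoxy‑2,6,10,14,18‑pentamethylnonadeca‑2,17‑dienoate
Product: 16 methyl (2R)‑2‑[(3S,6R)‑6‑[(4R,8R)‑8‑hydroperoxy‑4,8,12‑trimethyltridec‑11‑en‑1‑yl]‑6‑methyl‑1,2‑dioxan‑3‑yl]propanoate
Conditions: Et2NH (0.3 equiv), CF3CH2OH, rt; chromatography
Reagents that add atoms: none
Why: 6‑exo‑trig peroxy‑Michael (oxa‑Michael) addition of the C6 hydroperoxide to the enoate under amine catalysis in a protic fluorinated solvent (fast enolate protonation suppresses epoxide formation), in which C3 and C2 are set under substrate control from C6 through a chair transition state with the enoate arm and the long C6 chain equatorial and the C6 methyl axial (3S) and protonation anti to the ring (2R); this bias is only modest, so the (2R,3S) isomer is isolated by chromatography and the other C2/C3 isomers are recycled by base‑induced retro‑Michael equilibration, while the C14 hydroperoxide has no acceptor within reach and stays free.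

**Compound list**

1 | (R)‑(−)‑linalool, (3R)‑3,7‑dimethylocta‑1,6‑dien‑3‑ol | C=C[C@](C)(O)CCC=C(C)C | starting material
2 | (3S)‑1‑(9‑borabicyclo[3.3.1]nonan‑9‑yl)‑3,7‑dimethyloct‑6‑en‑3‑ol | CC(C)=CCC[C@@](C)(O)CCB1C2CCCC1CCC2 | intermediate
3 | (3R)‑3,7‑dimethyloct‑6‑ene‑1,3‑diol | OCC[C@](C)(O)CCC=C(C)C | intermediate
4 | (S)‑1‑bromo‑3‑chloro‑2‑methylpropane | ClC[C@H](C)CBr | starting material
5 | (3R)‑1‑[(5,7‑di‑tert‑butyl‑3‑phenyl‑2,3‑dihydro‑1,3‑benzoxazol‑2‑yl)oxy]‑3,7‑dimethyloct‑6‑en‑3‑ol (both epimers at the aminal carbon) | CC(C)=CCC[C@@](C)(O)CCOC1Oc2c(cc(cc2N1c1ccccc1)C(C)(C)C)C(C)(C)C | intermediate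
6 | (2R,6S)‑1‑chloro‑2,6,10‑trimethylundec‑9‑en‑6‑ol | ClC[C@H](C)CCC[C@](C)(O)CCC=C(C)C | intermediate
7 | (2R,6S)‑1‑iodo‑2,6,10‑trimethylundec‑9‑en‑6‑ol | IC[C@H](C)CCC[C@](C)(O)CCC=C(C)C | intermediate
8 | methyl 2‑(triphenyl‑λ5‑phosphanylidene)propanoate | COC(=O)C(C)=P(c1ccccc1)(c1ccccc1)c1ccccc1 | starting material
9 | (5R)‑5‑ethenyl‑5‑methyloxolan‑2‑ol (both anomers) | OC1CC[C@](C)(C=C)O1 | intermediate
10 | methyl (2E,6R)‑6‑hydroxy‑2,6‑dimethylocta‑2,7‑dienoate | COC(=O)/C(C)=C/CC[C@@](C)(O)C=C | intermediate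
11 | methyl (2E,6S)‑8‑(9‑borabicyclo[3.3.1]nonan‑9‑yl)‑6‑hydroxy‑2,6‑dimethyloct‑2‑enoate | COC(=O)/C(C)=C/CC[C@@](C)(O)CCB1C2CCCC1CCC2 | intermediate
12 | methyl (2E,6S,10R,14S)‑6,14‑dihydroxy‑2,6,10,14,18‑pentamethylnonadeca‑2,17‑dienoate | COC(=O)/C(C)=C/CC[C@@](C)(O)CCC[C@H](C)CCC[C@](C)(O)CCC=C(C)C | intermediate
13 | methyl (2E,6S,10R,14S)‑6,14‑bis[(diphenylphosphanyl)oxy]‑2,6,10,14,18‑pentamethylnonadeca‑2,17‑dienoate | COC(=O)/C(C)=C/CC[C@@](C)(OP(c1ccccc1)c1ccccc1)CCC[C@H](C)CCC[C@](C)(OP(c1ccccc1)c1ccccc1)CCC=C(C)C | intermediate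
14 | methyl (2E,6S,10R,14S)‑6,14‑bis{[(3,5‑dimethyl‑4‑oxidophenoxy)diphenylphosphaniumyl]oxy}‑2,6,10,14,18‑pentamethylnonadeca‑2,17‑dienoate (double zwitterion) | COC(=O)/C(C)=C/CC[C@@](C)(O[P+](c1ccccc1)(c1ccccc1)Oc1cc(C)c([O-])c(C)c1)CCC[C@H](C)CCC[C@](C)(O[P+](c1ccccc1)(c1ccccc1)Oc1cc(C)c([O-])c(C)c1)CCC=C(C)C | intermediate
15 | methyl (2E,6R,10R,14R)‑6,14‑dihydroperoxy‑2,6,10,14,18‑pentamethylnonadeca‑2,17‑dienoate | COC(=O)/C(C)=C/CC[C@](C)(OO)CCC[C@H](C)CCC[C@@](C)(OO)CCC=C(C)C | intermediate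
16 | methyl (2R)‑2‑[(3S,6R)‑6‑[(4R,8R)‑8‑hydroperoxy‑4,8,12‑trimethyltridec‑11‑en‑1‑yl]‑6‑methyl‑1,2‑dioxan‑3‑yl]propanoate | COC(=O)[C@H](C)[C@@H]1CC[C@@](C)(CCC[C@H](C)CCC[C@](C)(CCC=C(C)C)OO)OO1 | target

**Step count and risks**

Total steps: 7. Longest linear sequence: 6 steps (1 → 3 → 6 → 7 → 12 → 15 → 16; steps 1, 2, 3, 5, 6, 7).

Three steps most likely to fail:

Step 6 (the proposed new substitution). The risks are elimination, attack of HOO− at phosphorus instead of carbon, and oxidation of any residual trivalent phosphorus. The fallback uses known chemistry throughout: Lewis‑acid opening of tertiary oxetanes by H2O2 with inversion, then peroxide‑tolerant olefination and diimide reduction. It sets out from 3 and comes back at 16. Diol 3 is cyclised (n‑BuLi, TsCl, then n‑BuLi, THF) to (2R)‑2‑methyl‑2‑(4‑methylpent‑3‑en‑1‑yl)oxetane F1, which keeps the bought configuration. One portion of F1 is opened at the tertiary carbon with inversion (ethereal H2O2, Me3SiOTf, −78→0 °C) to (3S)‑3‑hydroperoxy‑3,7‑dimethyloct‑6‑en‑1‑ol F2 and oxidised (Dess–Martin periodinane) to the cyclic peroxy‑hemiacetal (5S)‑5‑methyl‑5‑(4‑methylpent‑3‑en‑1‑yl)‑1,2‑dioxolan‑3‑ol F3. The other portion is ozonised at the trisubstituted alkene and olefinated with 8 to the oxetane enoate F4, opened in the same way to the hydroperoxy alcohol F5, cyclised (Et2NH, CF3CH2OH; the C2/C3 isomers are separated here on the small fragment) to the dioxane alcohol F6 and oxidised (Dess–Martin periodinane) to the dioxane aldehyde F7. Purchased [(2R)‑3‑hydroxy‑2‑methylpropyl]triphenylphosphonium bromide F8 (2 equiv KN(SiMe3)2, THF, −78 °C) olefinates F7 to the (Z)‑homoallylic alcohol F9. I2/PPh3/imidazole gives the iodide F10 and PPh3 (MeCN, 50 °C) the phosphonium iodide F11. Its ylide (KN(SiMe3)2) condenses with F3 to the (Z,Z)‑diene hydroperoxide F12. Diimide (2‑nitrobenzenesulfonylhydrazide, Et3N, CH2Cl2) saturates only the two disubstituted alkenes and delivers 16.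

Step 2 (photochemical nickel coupling). The risks are 1,5‑hydrogen shift or 6‑exo cyclisation of the C12 radical and sluggish activation of the β‑branched bromide. The fallback sets out from 1 and comes back at 6: the alkylborane 2 of step 1 is not oxidised but coupled directly with 4 in a thermal alkyl–alkyl Suzuki reaction (Pd(OAc)2, PCy3, K3PO4·H2O, THF, rt; C–Br reacts, C–Cl survives). It makes no compound outside the list (F0).

Step 5 (sp3–sp3 Suzuki coupling with a β‑branched iodide). The risks are slow oxidative addition and β‑hydride elimination. The fallback sets out from 7 and comes back at 12. Copper‑catalysed coupling of 7 with vinylmagnesium bromide (Li2CuCl4 cat., THF, −20 °C→rt) gives (4R,8S)‑4,8,12‑trimethyltrideca‑1,11‑dien‑8‑ol F13. Cross‑metathesis of F13 with the vinyl carbinol 10 (second‑generation Hoveyda–Grubbs catalyst, CH2Cl2, 40 °C) gives the (7E)‑triene diol F14. Diimide (2‑nitrobenzenesulfonylhydrazide, Et3N) reduces only the new disubstituted alkene to give 12.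

**Further compounds**

F1 | step 6 | (2R)‑2‑methyl‑2‑(4‑methylpent‑3‑en‑1‑yl)oxetane | C[C@@]1(CCC=C(C)C)CCO1
F2 | step 6 | (3S)‑3‑hydroperoxy‑3,7‑dimethyloct‑6‑en‑1‑ol | OCC[C@@](C)(OO)CCC=C(C)C
F3 | step 6 | (5S)‑5‑methyl‑5‑(4‑methylpent‑3‑en‑1‑yl)‑1,2‑dioxolan‑3‑ol (both anomers) | OC1C[C@](C)(CCC=C(C)C)OO1
F4 | step 6 | methyl (2E)‑2‑methyl‑5‑[(2R)‑2‑methyloxetan‑2‑yl]pent‑2‑enoate | COC(=O)/C(C)=C/CC[C@]1(C)CCO1
F5 | step 6 | methyl (2E,6S)‑6‑hydroperoxy‑8‑hydroxy‑2,6‑dimethyloct‑2‑enoate | COC(=O)/C(C)=C/CC[C@](C)(OO)CCO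
F6 | step 6 | methyl (2R)‑2‑[(3S,6S)‑6‑(2‑hydroxyethyl)‑6‑methyl‑1,2‑dioxan‑3‑yl]propanoate | COC(=O)[C@H](C)[C@@H]1CC[C@@](C)(CCO)OO1
F7 | step 6 | methyl (2R)‑2‑[(3S,6S)‑6‑methyl‑6‑(2‑oxoethyl)‑1,2‑dioxan‑3‑yl]propanoate | COC(=O)[C@H](C)[C@@H]1CC[C@@](C)(CC=O)OO1
F8 | step 6 | [(2R)‑3‑hydroxy‑2‑methylpropyl]triphenylphosphonium bromide | OC[C@@H](C)C[P+](c1ccccc1)(c1ccccc1)c1ccccc1.[Br-]
F9 | step 6 | methyl (2R)‑2‑[(3S,6S)‑6‑[(2Z,4S)‑5‑hydroxy‑4‑methylpent‑2‑en‑1‑yl]‑6‑methyl‑1,2‑dioxan‑3‑yl]propanoate | COC(=O)[C@H](C)[C@@H]1CC[C@@](C)(C/C=C\[C@H](C)CO)OO1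
F10 | step 6 | methyl (2R)‑2‑[(3S,6S)‑6‑[(2Z,4S)‑5‑iodo‑4‑methylpent‑2‑en‑1‑yl]‑6‑methyl‑1,2‑dioxan‑3‑yl]propanoate | COC(=O)[C@H](C)[C@@H]1CC[C@@](C)(C/C=C\[C@H](C)CI)OO1
F11 | step 6 | triphenylphosphonium iodide from F10 (iodide replaced by PPh3+, 2S,3Z in the pentenyl chain) | COC(=O)[C@H](C)[C@@H]1CC[C@@](C)(C/C=C\[C@H](C)C[P+](c2ccccc2)(c2ccccc2)c2ccccc2)OO1.[I-]
F12 | step 6 | methyl (2R)‑2‑[(3S,6S)‑6‑[(2Z,4R,5Z,8S)‑8‑hydroperoxy‑4,8,12‑trimethyltrideca‑2,5,11‑trien‑1‑yl]‑6‑methyl‑1,2‑dioxan‑3‑yl]propanoate | COC(=O)[C@H](C)[C@@H]1CC[C@@](C)(C/C=C\[C@H](C)/C=C\C[C@](C)(CCC=C(C)C)OO)OO1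
F0 | step 2 | none | none
F13 | step 5 | (4R,8S)‑4,8,12‑trimethyltrideca‑1,11‑dien‑8‑ol | C=CC[C@H](C)CCC[C@](C)(O)CCC=C(C)C
F14 | step 5 | methyl (2E,6R,7E,10R,14S)‑6,14‑dihydroxy‑2,6,10,14,18‑pentamethylnonadeca‑2,7,17‑trienoate | COC(=O)/C(C)=C/CC[C@@](C)(O)/C=C/C[C@H](C)CCC[C@](C)(O)CCC=C(C)C
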